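The readings are simulated with constants of no real substance; the scatter is artificial.

A closed, stirred vessel charged with L and G turns L into X and J, and the three new flasks share their charge and time and differ in temperature, so the decision is which of them must be run and which can be read from the earlier runs.

the same everywhere: L 0.020 M
- winter: G 1.2 mol%; temperature 25 °C; run made earlier
- summer: G 5 mol%; temperature 50 °C; run made earlier
- blue: G 2.5 mol%; temperature 70 °C; time 80 min
- ochre: G 2.5 mol%; temperature 30 °C; time 80 min
- red: G 2.5 mol%; temperature 50 °C; time 80 min

- winter (time / min: X / %, J / %): 90.0: 17, 18; 180: 21, 25; 300: 34, 27; 360: 31, 24; 480: 41, 29; 600: 38, 28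
- summer (time / min: X / %, J / %): 15.0: 35, 28; 20.0: 40, 29; 40.0: 41, 30; 60.0: 46, 30; 120: 43, 25; 150: 45, 27

(readings scatter by 2 percentage points)



- the flask with the highest share of X in all that became X or J ("all alike" if they lie within 1.5 percentage points) (blue / ochre / red / all alike)
- share of X in all that became X or J, blue
- share of X in all that became X or J, ochre
- share of X in all that became X or J, red

In the summer run X and J together stand at 69.0% after 20.0 min and 72.0% after 150 min, while the share of X reads 58.0% and then 62.5%, so, within the scatter, the share seems to go on moving after the total has levelled. The working assumption here is that G moves it. Each new flask receives 2.00 min; call this the catalyst dose, the loading of G multiplied by the time, and take equal doses at one temperature and one charge of L to give equal shares.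

Red then matches the summer run at 40.0 min, where the reading gives 57.7%, so red needs no run. Ochre matches the winter run at 167 min, and the winter reading at 180 min gives 45.7%, a share carried over to ochre with caution, ochre being 5.00 K warmer. Blue is hotter than either earlier run, so it has no match, this reckoning gives it no number, and blue is the flask to run.

The forecast, unlike this reckoning, does give blue a number and puts blue highest, with 63% (58% to 69%) for blue, 52% (47% to 57%) for ochre and 58.5% (55% to 62%) for red, noting that “The early share also looks higher when hotter”.

The flasks give 50.0% in blue, 54.8% in ochre and 60.5% in red, so red stands highest.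

    L + G → E (k = 0.140 M⁻¹ s⁻¹, Ea = 49.0 kJ mol⁻¹)
    L ⇌ X (K = 1.40, k = 0.00170 s⁻¹, Ea = 97.0 kJ mol⁻¹, ΔH = −11.0 kJ mol⁻¹)
    X + G ⇌ J + G, rate k3*[G]*[X] forward; the back reaction follows from the equilibrium constant (K = 1.00, k = 10.0 M⁻¹ s⁻¹, Ea = 60.0 kJ mol⁻¹, ΔH = 20.0 kJ mol⁻¹)
    J ⇌ L (k = 0.0120 s⁻¹, Ea = 93.0 kJ mol⁻¹)
    (constants at 70 °C)

Ochre reached its 54.8% on a dose of 2.00 min. Its neighbour, the same flask with 10 mol% of G, receives 8.00 min, which is 4.00 times ochre's dose and more than the 7.20 min of the winter run at its last reading, so the reckoning, stretched across the 5.00 K between them, looks to that reading's 57.6%. The neighbour gives 67.5%, with X at 31.7% and L at 47% of the charge.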